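The free catalyst is the worker here, and I want to know how much target it makes in each flask.

    starting material + free catalyst ⇌ catalyst intermediate A (K1 = 4.4 M⁻¹, k1 = 0.66 M⁻¹ s⁻¹, Ea1 = 63.0 kJ mol⁻¹, ΔH1 = 14.0 kJ mol⁻¹)
    second substrate + free catalyst ⇌ catalyst intermediate B (K2 = 380 M⁻¹, k2 = 0.34 M⁻¹ s⁻¹, Ea2 = 60.0 kJ mol⁻¹, ΔH2 = −17.0 kJ mol⁻¹)
    reagent + catalyst intermediate A → free catalyst + target (k3 = 0.11 M⁻¹ s⁻¹, Ea3 = 60.0 kJ mol⁻¹)
    reagent + catalyst intermediate B → free catalyst + second product (k4 = 0.32 M⁻¹ s⁻¹, Ea4 = 52.0 kJ mol⁻¹)
    free catalyst + target ⇌ idle complex, settled at all times (K5 = 9.0 M⁻¹, ΔH5 = −21.0 kJ mol⁻¹)
    (constants at 25 °C)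

| setting | cedar | maple | larch | oak | ash |
|---|---|---|---|---|---|
| starting material | 0.20 M | 0.20 M | 0.20 M | 0.20 M | 0.20 M |
| second substrate | 0.500 equiv | 0.500 equiv | 0.500 equiv (in portions, 5, over 2.5 min) | 0.500 equiv | 0.500 equiv (fed, over 2.5 min) |
| reagent | 1.05 equiv (fed, over 2.5 min) | 1.05 equiv | 1.05 equiv | 1.05 equiv | 1.05 equiv |
| free catalyst | 10 mol% | 10 mol% | 10 mol% | 10 mol% | 10 mol% |
| temperature | 25 °C | 25 °C | 25 °C |  |  |
| time | 3.0 min | 3.0 min | 3.0 min | 3.0 min | 3.0 min |
| remark | all else is in the flask from the start; the feed brings no volume worth counting | everything together at the start | first portion at the start, last at 2.5 min | everything together at the start at −5 °C, warmed to 25 °C at 2.5 min | the addition at −5 °C, then warmed to 25 °C; the feed brings no volume worth counting |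

- what is said of target includes idle complex
- the constants hold at 25 °C; other temperatures follow from the activation energies and enthalpies

* which flask leads in amount of target, in percent of the starting material charged ("all alike" within 1.5 percentage points) (cedar / maple / larch / oak / ash / all alike)
* how much target is there at the end, in percent of the starting material charged: cedar
* how much target is there at the end, in percent of the starting material charged: maple
* how much target is there at the end, in percent of the starting material charged: larch
* how much target is there at the end, in percent of the starting material charged: oak
* how much target is there at the end, in percent of the starting material charged: ash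

I turn constants into times at the charged amounts, and I start with maple, where everything goes in together. Take the main round by itself. Free catalyst meets starting material once in 7.58 s. Reagent stands at 0.210 M. Catalyst intermediate A falls apart in 6.67 s and meets reagent once in 43.3 s; the meeting times are pseudo-first-order, with the partner held at its charge. Balancing the making and the loss gives intermediate A at 0.763 of the free catalyst.

I call the target pace the target that a run makes if reagent and the catalyst's shares stay as they are at the start, in percent of the starting material charged. It is the rate constant of step 3, times reagent, times intermediate A, times the time, over the charge. With 0.0200 M of catalyst, the main round gives 18.0%.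

Now I add the second substrate, at 0.100 M. Its binding constant times its charge is 38, which looks like a trap for the catalyst. But catalyst intermediate B falls apart in 18.6 min and meets reagent once in 14.9 s, so reagent clears it far sooner. Intermediate B therefore stands at 0.499 of the free catalyst, and the pace drops to 14.0%. With both rounds running, this is the figure I carry: the target pace, the target made if reagent and the catalyst's shares stay as they are at the start.

Then comes the rest. At these shares the two product steps would use 38.8% of the reagent, so I take its mean at 80.6% of charge. The idle complex, at the run's mean target, adds 0.126 to the catalyst's count, in units of free catalyst. Together these bring maple to 10.7%. I leave aside the shifts in the shares themselves.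

For larch, the second substrate comes in portions, so I place it between that figure and 13.8%, and I expect it to lead maple. For cedar, I take reagent at half its charge, which gives 6.06%. Oak and ash are warm for 30.0 s, worth 2.34% at the pace, before anything from the cold stretch. My reckoning stops there.

The forecast names larch: cedar 6.4%, maple 11%, larch 12.3%, oak 2.6%, ash 2.7%. Its ground for the leader is “little second substrate early frees catalyst”. Its maple stands a little above mine.

The simulation gives larch the lead: cedar 6.16%, maple 11.1%, larch 12.6%, oak 2.64%, ash 2.75%. The forecast holds, and larch leads maple by 1.5 percentage points against a margin of 1.5 points. Maple keeps 0.789 of its target pace. The neighbour of larch with 1.80 equiv of reagent has a pace of 24.9% at its charges. Maple's kept part turns that into 19.6%, and that neighbour of larch ends with 20.4% of target.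

(The rate constants are made up; no experiment stands behind them.)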